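The numbering used is that of the decahydronaphthalene core of the target (C1 bears the acid chain, C5 the quinonylmethyl group; ring A = C1–C4, C4a, C8a). The route rests on disconnecting the C4–C4a bond. A copper-catalysed asymmetric conjugate addition of a chloro-dienylalane to 3-methylcyclohex-2-enone sets quaternary C8a. The key step then joins C4 to C4a by intramolecular ketone-enolate alkylation, closing ring A and fixing the trans fusion by equilibration of the still epimerisable C4a. It exploits that C4a lies between the C5 carbonyl and quaternary C8a, so only its enolate reaches C4. The precursor is a monocyclic chloro ketone carrying the intact diene; the C5 carbonyl later builds C5 and C6.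

Key step: step 5

Remark: pent-3-yn-1-ol, 3-methylcyclohex-2-en-1-one and 4-methoxy-2-methylphenol are taken as commercial; bicyclic intermediates are named with the target numbering throughout.

Step 1
Reactants: 1 pent-3-yn-1-ol
Product: 3 3-iodo-4-methylpent-3-en-1-ol, via alkenylmagnesium bromide 2 (not isolated)
Conditions: MeMgBr (4 equiv), Fe(acac)3 (10 mol %), THF, 0 °C; then I2, −40 → 0 °C
Reagents that add atoms: methylmagnesium bromide (C[Mg]Br); iodine (II)
Why: Iron-catalysed syn-carbomagnesiation of the homopropargylic alkoxide should place methyl on the distal alkyne carbon and magnesium on the proximal one (five-membered chelate), and iodinolysis of the C–Mg bond then gives the vinyl iodide, which has no E/Z issue because the new terminus carries two methyl groups.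

Step 2
Reactants: 3 3-iodo-4-methylpent-3-en-1-ol
Product: 4 5-chloro-3-iodo-2-methylpent-2-ene
Conditions: PPh3, N-chlorosuccinimide, CH2Cl2, 0 °C
Reagents that add atoms: N-chlorosuccinimide (O=C1CCC(=O)N1Cl)
Why: Appel-type chlorination should convert the primary alcohol into the chloride by SN2 displacement of the oxyphosphonium ion without touching the vinyl iodide.

Step 3
Reactants: 4 5-chloro-3-iodo-2-methylpent-2-ene
Product: 5 5-chloro-3-ethynyl-2-methylpent-2-ene
Conditions: HC≡CMgBr, ZnBr2, THF, 0 °C; then 4, Pd(PPh3)4 (5 mol %), 25 → 50 °C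
Reagents that add atoms: ethynylmagnesium bromide (C#C[Mg]Br)
Why: Negishi coupling of the alkenyl iodide with ethynylzinc bromide should give the conjugated enyne, the primary alkyl chloride being inert to the palladium catalyst under these conditions.

Step 4
Reactants: 5 5-chloro-3-ethynyl-2-methylpent-2-ene; 6 3-methylcyclohex-2-en-1-one
Product: 9 (3R)-3-[5-chloro-3-(propan-2-ylidene)pent-1-en-2-yl]-3-methylcyclohexan-1-one, via alkenylalane 7 (not isolated), via aluminium enolate 8 (not isolated)
Conditions: i-Bu2AlH, NiCl2(dppp) (3 mol %), THF, 0 → 22 °C; then 6, Cu(thiophene-2-carboxylate) (5 mol %), chiral phosphinamine ligand Ph2PN[CH(CH3)(2-naphthyl)]2 (enantiomer giving the (R)-ketone), Et2O, −30 °C; aq. NH4Cl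
Reagents that add atoms: none
Why: Nickel-catalysed α-selective hydroalumination should put aluminium on the internal alkyne carbon, and copper-catalysed asymmetric conjugate addition of this alkenylalane then transfers the dienyl group to the β-carbon of the enone, the chiral copper complex selecting the enone face that gives the (R)-configured quaternary centre (future C8a).

Step 5
Reactants: 9 (3R)-3-[5-chloro-3-(propan-2-ylidene)pent-1-en-2-yl]-3-methylcyclohexan-1-one
Product: 12 (4aS,8aR)-8a-methyl-1-methylidene-2-(propan-2-ylidene)decahydronaphthalen-5-one (trans-fused), via potassium enolate 10 (not isolated), via cis-fused epimer 11 (not isolated)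
Conditions: KOt-Bu (1.5 equiv), t-BuOH–THF, 25 → 45 °C, held until the trans/cis composition no longer changes
Reagents that add atoms: none
Why: KOt-Bu enolises ketone 9 reversibly toward both α-carbons, but only the enolate carbon lying between the carbonyl and the quaternary centre (future C4a) can reach the primary chloride, so an SN2 C-alkylation forms the C4–C4a bond and closes ring A. The closest known reaction type is the intramolecular ketone-enolate alkylation that completes methylenecyclohexane annulations of cyclic enones. Ring A is closed in the 6-exo-tet mode, whereas O-alkylation or attack by the other α-carbon would require an eight-membered or bridged ring. The new stereocentre C4a is set under thermodynamic control: it remains α to the carbonyl, so any cis-fused ketone 11 should epimerise through its enolate to the trans-fused ketone 12, in which the axial C8a methyl meets only two syn-axial hydrogens because C2 and C5 are trigonal. The step needs substitution to win over E2 loss of HCl and over intermolecular alkylation, which the primary chloride, the six-membered transition state and moderate dilution should secure.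

Step 6
Reactants: 12 (4aS,8aR)-8a-methyl-1-methylidene-2-(propan-2-ylidene)decahydronaphthalen-5-one
Product: 13 (4aS,8aR)-8a-methyl-1-methylidene-2-(propan-2-ylidene)-1,2,3,4,4a,7,8,8a-octahydronaphthalen-5-yl trifluoromethanesulfonate
Conditions: KN(SiMe3)2, THF, −78 °C; then PhNTf2, −78 → 0 °C
Reagents that add atoms: N-phenylbis(trifluoromethanesulfonimide) (O=S(=O)(N(c1ccccc1)S(=O)(=O)C(F)(F)F)C(F)(F)F)
Why: Kinetic deprotonation should occur at the unhindered C6 methylene and not at the C4a methine beside the quaternary carbon, and O-sulfonylation of that enolate gives the C5=C6 enol triflate (enol triflate formation).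

Step 7
Reactants: 13 (4aS,8aR)-8a-methyl-1-methylidene-2-(propan-2-ylidene)-1,2,3,4,4a,7,8,8a-octahydronaphthalen-5-yl trifluoromethanesulfonate
Product: 15 ethyl 3-[(1S,4aS,8aS)-8a-methyl-2-(propan-2-ylidene)-5-(trifluoromethanesulfonyloxy)-1,2,3,4,4a,7,8,8a-octahydronaphthalen-1-yl]propanoate, via B-alkyl-9-BBN 14 (not isolated)
Conditions: 9-BBN, THF, 0 → 25 °C; then BrCH2CO2Et, potassium 2,6-di-tert-butylphenoxide, THF, 0 → 25 °C
Reagents that add atoms: ethyl bromoacetate (CCOC(=O)CBr)
Why: 9-BBN should hydroborate only the 1,1-disubstituted methylidene, boron going to the terminal carbon and hydrogen to C1 from the face opposite the axial C8a methyl (so the chain ends cis to that methyl), and the B-alkyl group then migrates onto the enolate of ethyl bromoacetate with loss of bromide (α-alkylation of an α-bromo ester by a B-alkyl-9-BBN).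

Step 8
Reactants: 15 ethyl 3-[(1S,4aS,8aS)-8a-methyl-2-(propan-2-ylidene)-5-(trifluoromethanesulfonyloxy)-1,2,3,4,4a,7,8,8a-octahydronaphthalen-1-yl]propanoate
Product: 16 ethyl 3-[(1S,4aS,8aS)-5-formyl-8a-methyl-2-(propan-2-ylidene)-1,2,3,4,4a,7,8,8a-octahydronaphthalen-1-yl]propanoate
Conditions: CO (1 atm), Bu3SnH (slow addition), Pd(PPh3)4 (5 mol %), LiCl, THF, 50 °C
Reagents that add atoms: carbon monoxide ([C-]#[O+])
Why: Palladium-catalysed formylation of the enol triflate (oxidative addition, CO insertion, hydride transfer from the tin hydride) should give the α,β-unsaturated aldehyde without affecting the ester or the tetrasubstituted alkene.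

Step 9
Reactants: 16 ethyl 3-[(1S,4aS,8aS)-5-formyl-8a-methyl-2-(propan-2-ylidene)-1,2,3,4,4a,7,8,8a-octahydronaphthalen-1-yl]propanoate
Product: 18 ethyl 3-[(1S,4aR,6S,8aR)-5-formyl-6,8a-dimethyl-2-(propan-2-ylidene)decahydronaphthalen-1-yl]propanoate (both C5 epimers), via trimethylsilyl enol ether 17 (not isolated)
Conditions: Me2CuLi (from MeLi and CuI), Me3SiCl, THF, −78 °C; then 1 M HCl, THF, 0 °C
Reagents that add atoms: lithium dimethylcuprate ([Li+].C[Cu-]C)
Why: Silyl-chloride-accelerated 1,4-addition of the cuprate to the enal should deliver methyl to C6 axially (antiperiplanar attack on the half-chair, on the face of H-4a, which carries only hydrogens), placing it trans to the C8a methyl, and mild acid cleaves the silyl enol ether to the aldehyde.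

Step 10
Reactants: 19 4-methoxy-2-methylphenol
Product: 20 2-hydroxy-5-methoxy-3-methylbenzaldehyde
Conditions: (CH2O)n, MgCl2, Et3N, MeCN, reflux
Reagents that add atoms: paraformaldehyde, as formaldehyde (C=O)
Why: Magnesium-mediated ortho-formylation of the phenol (Casnati–Skattebøl reaction) should occur at the only free ortho position through a magnesium phenoxide–formaldehyde chelate.

Step 11
Reactants: 20 2-hydroxy-5-methoxy-3-methylbenzaldehyde
Product: 21 2,5-dimethoxy-3-methylbenzaldehyde
Conditions: MeI, K2CO3, DMF, 25 °C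
Reagents that add atoms: iodomethane (CI)
Why: Williamson O-methylation of the phenoxide should proceed cleanly.

Step 12
Reactants: 21 2,5-dimethoxy-3-methylbenzaldehyde
Product: 22 (2,5-dimethoxy-3-methylphenyl)methanol
Conditions: NaBH4, MeOH, 0 °C
Reagents that add atoms: none
Why: Hydride reduction of the aldehyde should give the benzylic alcohol.

Step 13
Reactants: 22 (2,5-dimethoxy-3-methylphenyl)methanol
Product: 23 1-(bromomethyl)-2,5-dimethoxy-3-methylbenzene
Conditions: PBr3, CH2Cl2, 0 °C
Reagents that add atoms: phosphorus tribromide (BrP(Br)Br)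
Why: Bromination of the benzylic alcohol by SN2 displacement of its phosphite ester should give the bromide.

Step 14
Reactants: 18 ethyl 3-[(1S,4aR,6S,8aR)-5-formyl-6,8a-dimethyl-2-(propan-2-ylidene)decahydronaphthalen-1-yl]propanoate; 23 1-(bromomethyl)-2,5-dimethoxy-3-methylbenzene
Product: 25 ethyl 3-[(1S,4aS,5R,6S,8aS)-5-[(2,5-dimethoxy-3-methylphenyl)methyl]-5-formyl-6,8a-dimethyl-2-(propan-2-ylidene)decahydronaphthalen-1-yl]propanoate, via potassium enolate 24 (not isolated)
Conditions: KOt-Bu (1.05 equiv), THF–t-BuOH, 0 °C; then 23, 0 → 25 °C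
Reagents that add atoms: none
Why: C-Alkylation of the thermodynamically favoured aldehyde enolate (the aldehyde α-H is far more acidic than the ester α-H) by the benzylic bromide should occur at C5 from the equatorial direction, opposite the syn-axial C8a methyl that blocks the axial face, so the benzyl group ends cis to the C6 methyl and the formyl group axial (enolate alkylation forming a quaternary centre).

Step 15
Reactants: 25 ethyl 3-[(1S,4aS,5R,6S,8aS)-5-[(2,5-dimethoxy-3-methylphenyl)methyl]-5-formyl-6,8a-dimethyl-2-(propan-2-ylidene)decahydronaphthalen-1-yl]propanoate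
Product: 28 3-[(1S,4aR,5S,6S,8aR)-5-[(2,5-dimethoxy-3-methylphenyl)methyl]-5,6,8a-trimethyl-2-(propan-2-ylidene)decahydronaphthalen-1-yl]propanoic acid, via lithium carboxylate 26 (not isolated), via carboxylate hydrazone 27 (not isolated)
Conditions: LiOH, THF–H2O, 25 °C; then N2H4·H2O, KOH, diethylene glycol, 130 → 200 °C; HCl work-up
Reagents that add atoms: lithium hydroxide ([Li+].[OH-])
Why: Saponification frees the carboxylate, and Wolff–Kishner reduction of the non-enolisable neopentyl aldehyde through its hydrazone should turn the axial formyl group into the C5 methyl without affecting the tetrasubstituted alkene or the aryl methyl ethers.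

Step 16
Reactants: 28 3-[(1S,4aR,5S,6S,8aR)-5-[(2,5-dimethoxy-3-methylphenyl)methyl]-5,6,8a-trimethyl-2-(propan-2-ylidene)decahydronaphthalen-1-yl]propanoic acid
Product: 29 3-[(1S,4aR,5S,6S,8aR)-5,6,8a-trimethyl-5-[(5-methyl-3,6-dioxocyclohexa-1,4-dien-1-yl)methyl]-2-(propan-2-ylidene)decahydronaphthalen-1-yl]propanoic acid (CNP0271365.1)
Conditions: (NH4)2Ce(NO3)6, MeCN–H2O, 0 °C
Reagents that add atoms: water (O)
Why: Oxidative demethylation of the 1,4-dimethoxyarene (two one-electron oxidations, water supplying the carbonyl oxygens) should give the 1,4-benzoquinone, the acid and the tetrasubstituted alkene tolerating the brief cold treatment.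

Compound list
1 | pent-3-yn-1-ol | CC#CCCO | starting material
2 | [5-(bromomagnesiooxy)-2-methylpent-2-en-3-yl]magnesium bromide | CC(C)=C([Mg]Br)CCO[Mg]Br | intermediate
3 | 3-iodo-4-methylpent-3-en-1-ol | CC(C)=C(I)CCO | intermediate
4 | 5-chloro-3-iodo-2-methylpent-2-ene | CC(C)=C(I)CCCl | intermediate
5 | 5-chloro-3-ethynyl-2-methylpent-2-ene | C#CC(=C(C)C)CCCl | intermediate
6 | 3-methylcyclohex-2-en-1-one | CC1=CC(=O)CCC1 | starting material
7 | [5-chloro-3-(propan-2-ylidene)pent-1-en-2-yl]bis(2-methylpropyl)alane | C=C([Al](CC(C)C)CC(C)C)C(=C(C)C)CCCl | intermediate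
8 | diisobutylaluminium enolate of ketone 9 | ClCCC(=C(C)C)C(=C)[C@]1(C)CCCC(O[Al](CC(C)C)CC(C)C)=C1 | intermediate
9 | (3R)-3-[5-chloro-3-(propan-2-ylidene)pent-1-en-2-yl]-3-methylcyclohexan-1-one | ClCCC(=C(C)C)C(=C)[C@]1(C)CCCC(=O)C1 | intermediate
10 | potassium enolate of ketone 9 toward the future C4a | ClCCC(=C(C)C)C(=C)[C@]1(C)CCCC([O-])=C1.[K+] | intermediate
11 | (4aR,8aR)-8a-methyl-1-methylidene-2-(propan-2-ylidene)decahydronaphthalen-5-one (cis-fused) | O=C2[C@@H]3CCC(=C(C)C)C(=C)[C@]3(C)CCC2 | intermediate
12 | (4aS,8aR)-8a-methyl-1-methylidene-2-(propan-2-ylidene)decahydronaphthalen-5-one (trans-fused) | O=C2[C@H]3CCC(=C(C)C)C(=C)[C@]3(C)CCC2 | intermediate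
13 | (4aS,8aR)-8a-methyl-1-methylidene-2-(propan-2-ylidene)-1,2,3,4,4a,7,8,8a-octahydronaphthalen-5-yl trifluoromethanesulfonate | FC(F)(F)S(=O)(=O)OC=2[C@H]3CCC(=C(C)C)C(=C)[C@]3(C)CCC=2 | intermediate
14 | B-alkyl-9-borabicyclo[3.3.1]nonane adduct of 13 (boron on the former methylidene carbon) | FC(F)(F)S(=O)(=O)OC=2[C@H]3CCC(=C(C)C)[C@@H](CB4C5CCCC4CCC5)[C@]3(C)CCC=2 | intermediate
15 | ethyl 3-[(1S,4aS,8aS)-8a-methyl-2-(propan-2-ylidene)-5-(trifluoromethanesulfonyloxy)-1,2,3,4,4a,7,8,8a-octahydronaphthalen-1-yl]propanoate | FC(F)(F)S(=O)(=O)OC=2[C@H]3CCC(=C(C)C)[C@@H](CCC(=O)OCC)[C@]3(C)CCC=2 | intermediate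
16 | ethyl 3-[(1S,4aS,8aS)-5-formyl-8a-methyl-2-(propan-2-ylidene)-1,2,3,4,4a,7,8,8a-octahydronaphthalen-1-yl]propanoate | O=CC=2[C@H]3CCC(=C(C)C)[C@@H](CCC(=O)OCC)[C@]3(C)CCC=2 | intermediate
17 | trimethylsilyl enol ether of aldehyde 18 | C[Si](C)(C)OC=C2[C@H]3CCC(=C(C)C)[C@@H](CCC(=O)OCC)[C@]3(C)CC[C@@H]2C | intermediate
18 | ethyl 3-[(1S,4aR,6S,8aR)-5-formyl-6,8a-dimethyl-2-(propan-2-ylidene)decahydronaphthalen-1-yl]propanoate (both C5 epimers) | O=CC2[C@H]3CCC(=C(C)C)[C@@H](CCC(=O)OCC)[C@]3(C)CC[C@@H]2C | intermediate
19 | 4-methoxy-2-methylphenol | COc1ccc(O)c(C)c1 | starting material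
20 | 2-hydroxy-5-methoxy-3-methylbenzaldehyde | COc1cc(C)c(O)c(C=O)c1 | intermediate
21 | 2,5-dimethoxy-3-methylbenzaldehyde | COc1cc(C)c(OC)c(C=O)c1 | intermediate
22 | (2,5-dimethoxy-3-methylphenyl)methanol | COc1cc(C)c(OC)c(CO)c1 | intermediate
23 | 1-(bromomethyl)-2,5-dimethoxy-3-methylbenzene | COc1cc(C)c(OC)c(CBr)c1 | intermediate
24 | potassium enolate of aldehyde 18 | [O-]C=C2[C@H]3CCC(=C(C)C)[C@@H](CCC(=O)OCC)[C@]3(C)CC[C@@H]2C.[K+] | intermediate
25 | ethyl 3-[(1S,4aS,5R,6S,8aS)-5-[(2,5-dimethoxy-3-methylphenyl)methyl]-5-formyl-6,8a-dimethyl-2-(propan-2-ylidene)decahydronaphthalen-1-yl]propanoate | COc1cc(C)c(OC)c(C[C@]2(C=O)[C@H]3CCC(=C(C)C)[C@@H](CCC(=O)OCC)[C@]3(C)CC[C@@H]2C)c1 | intermediate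
26 | lithium carboxylate from saponification of 25 | COc1cc(C)c(OC)c(C[C@]2(C=O)[C@H]3CCC(=C(C)C)[C@@H](CCC(=O)[O-])[C@]3(C)CC[C@@H]2C)c1.[Li+] | intermediate
27 | hydrazone of the formyl carboxylate (potassium salt) | COc1cc(C)c(OC)c(C[C@]2(C=NN)[C@H]3CCC(=C(C)C)[C@@H](CCC(=O)[O-])[C@]3(C)CC[C@@H]2C)c1.[K+] | intermediate
28 | 3-[(1S,4aR,5S,6S,8aR)-5-[(2,5-dimethoxy-3-methylphenyl)methyl]-5,6,8a-trimethyl-2-(propan-2-ylidene)decahydronaphthalen-1-yl]propanoic acid | COc1cc(C)c(OC)c(C[C@]2(C)[C@H]3CCC(=C(C)C)[C@@H](CCC(=O)O)[C@]3(C)CC[C@@H]2C)c1 | intermediate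
29 | 3-[(1S,4aR,5S,6S,8aR)-5,6,8a-trimethyl-5-[(5-methyl-3,6-dioxocyclohexa-1,4-dien-1-yl)methyl]-2-(propan-2-ylidene)decahydronaphthalen-1-yl]propanoic acid | CC1=CC(=O)C=C(C[C@]2(C)[C@H]3CCC(=C(C)C)[C@@H](CCC(=O)O)[C@]3(C)CC[C@@H]2C)C1=O | target

Total step count: 16. Longest linear sequence: 12 steps (steps 1–9, then 14–16); the arene branch (steps 10–13) joins at step 14.

Steps most likely to fail

Step 4. The hindered, α-branched dienyl group may transfer from aluminium to copper slowly or with weak face selection. The fallback exchanges the roles of the two carbon groups at the quaternary centre. Starting from enyne 5, alkenylalane 7 is quenched with I2 to give 5-chloro-2-iodo-3-(propan-2-ylidene)pent-1-ene F1. Iodine–lithium exchange (t-BuLi, −78 °C), 1,2-addition to commercial 3-ethoxycyclohex-2-en-1-one and aqueous HCl (carbonyl transposition of the vinylogous ester) should give 3-[5-chloro-3-(propan-2-ylidene)pent-1-en-2-yl]cyclohex-2-en-1-one F2. Copper-catalysed asymmetric 1,4-addition of MeMgBr with Cu(OTf)2 and a chiral imidazolinium (N-heterocyclic carbene) ligand, a catalyst class that favours 1,4- over 1,6-addition on 3-alkenylcyclohexenones, then installs the methyl group and returns to ketone 9.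

Step 14. O-alkylation of the hindered aldehyde enolate, or base-induced condensation of the ester side chain, may compete with C-benzylation. In the fallback the trimethylsilyl enol ether 17 from step 9 is isolated by non-aqueous work-up and treated with bromide 23 and ZnBr2 in CH2Cl2. This is a Lewis-acid-mediated α-alkylation of a silyl enol ether by an ortho-methoxy-stabilised benzylic cation under non-basic conditions. The same equatorial approach applies and aldehyde 25 is reached directly, so this fallback makes no new compound (F0).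

Step 7. Migration of the β-branched alkyl group from boron to the bromoacetate enolate may be sluggish, or the base may attack the enol triflate. The fallback makes the carbon–carbon bond by olefination instead. Alkylborane 14 is oxidised (NaBO3·4H2O, THF–H2O) to the hydroxymethyl triflate F3. Dess–Martin oxidation gives the formyl triflate F4, used at once to avoid epimerisation or alkene migration. Wittig reaction with Ph3P=CHCO2Et gives the (E)-enoate triflate F5. Conjugate reduction with [(Ph3P)CuH]6, which should leave the enol triflate and the tetrasubstituted alkene untouched, returns to ester 15.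

Further compounds
F1 | step 4 | 5-chloro-2-iodo-3-(propan-2-ylidene)pent-1-ene | C=C(I)C(=C(C)C)CCCl
F2 | step 4 | 3-[5-chloro-3-(propan-2-ylidene)pent-1-en-2-yl]cyclohex-2-en-1-one | O=C1C=C(CCC1)C(=C)C(=C(C)C)CCCl
F0 | step 14 | none | none
F3 | step 7 | hydroxymethyl triflate (1-hydroxymethyl analogue of 15) | FC(F)(F)S(=O)(=O)OC=2[C@H]3CCC(=C(C)C)[C@@H](CO)[C@]3(C)CCC=2
F4 | step 7 | formyl triflate (1-formyl analogue of 15) | FC(F)(F)S(=O)(=O)OC=2[C@H]3CCC(=C(C)C)[C@@H](C=O)[C@]3(C)CCC=2
F5 | step 7 | (E)-enoate triflate (2,3-didehydro analogue of 15) | FC(F)(F)S(=O)(=O)OC=2[C@H]3CCC(=C(C)C)[C@@H](/C=C/C(=O)OCC)[C@]3(C)CCC=2
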